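**Retrosynthetic overview**
- The strategy rests on the 4H-pyran-4-one C ring (O1–C2–C3–C4–C4a–C8a). It is cut at C4a–C4, C4–C3 and O1–C2, so C4 is carbon monoxide, C2/C3 are a terminal arylacetylene carrying ring B, and O1/C8a/C4a are an ortho-iodophenol.
- On the hexasubstituted A ring, O1 (on C8a) is para to the 6-oxygen (on C6), so ring A is built as a differentiated hydroquinone. The sequence from 1,2,4-trimethoxybenzene is ortho-metalation/hydroxylation (future O6), para-bromination, MOM protection, Br/Li exchange/hydroxylation (future O1), then iodination of the last C–H (future C4a).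
- Ring B comes from 2-hydroxy-6-methoxybenzaldehyde by MOM protection and one-carbon homologation to the alkyne.
- Ring order: A and B are bought as benzene rings. C is the only ring formed, in the three-component union that also joins the fragments. Acid removal of the two MOM groups ends the route.

Key step: step 8

Remark on the chemistry: the target has no stereocentre and its SMILES has no stereodescriptor. Rotation about C2–C1' (flanked on the pyranone side only by O1 and C3–H) is fast, so there is no enantiomer to select and the achiral compound is the goal.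

**Step 1**
Reactants: 1 1,2,4-trimethoxybenzene
Product: 4 2,3,6-trimethoxyphenol, via aryllithium 2 (not isolated), via dimethyl arylboronate 3 (not isolated)
Conditions: n-BuLi, THF, 0 °C → rt; B(OMe)3, −78 °C → rt; AcOH, 30% aq. H2O2, 0 °C → rt
Reagents that add atoms: hydrogen peroxide OO (the phenol oxygen); n-butyllithium [Li]CCCC and trimethyl borate COB(OC)OC (atoms only in intermediates 2 and 3)
Why: Directed ortho-metalation followed by borylation and peroxide oxidation (1,2-aryl shift from boron to oxygen): the C3–H of 1 lies between two methoxy groups, is the most acidic ring proton and gives a doubly coordinated aryllithium, so the new oxygen should enter only there.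

**Step 2**
Reactants: 4 2,3,6-trimethoxyphenol
Product: 5 4-bromo-2,3,6-trimethoxyphenol
Conditions: NBS (1.0 equiv), MeCN, −20 → 0 °C, dark
Reagents that add atoms: N-bromosuccinimide O=C1CCC(=O)N1Br
Why: Electrophilic aromatic bromination: C4 is para to the free hydroxyl, the strongest donor on the ring, and ortho to the 3-methoxy group, while C5 is activated only by ethers of which the para one (2-OMe) is twisted out of conjugation by its two neighbours, so one equivalent of NBS in the cold should substitute C4.

**Step 3**
Reactants: 5 4-bromo-2,3,6-trimethoxyphenol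
Product: 6 1-bromo-2,3,5-trimethoxy-4-(methoxymethoxy)benzene
Conditions: MOMCl, i-Pr2NEt, CH2Cl2, 0 °C → rt
Reagents that add atoms: chloromethyl methyl ether COCCl
Why: O-alkylation of a phenol with a chloromethyl ether (MOM protection): the small, highly reactive electrophile reaches the oxygen flanked by two methoxy groups, and the resulting acetal tolerates the organolithium, the iodination and the basic carbonylation ahead while masking the future 6-OH.

**Step 4**
Reactants: 6 1-bromo-2,3,5-trimethoxy-4-(methoxymethoxy)benzene
Product: 9 2,3,5-trimethoxy-4-(methoxymethoxy)phenol, via aryllithium 7 (not isolated), via dimethyl arylboronate 8 (not isolated)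
Conditions: n-BuLi, THF, −78 °C; B(OMe)3, −78 → 0 °C; AcOH, 30% aq. H2O2, 0 °C → rt
Reagents that add atoms: hydrogen peroxide OO (the phenol oxygen); n-butyllithium [Li]CCCC and trimethyl borate COB(OC)OC (atoms only in intermediates 7 and 8)
Why: Bromine–lithium exchange, borate trapping and peroxide oxidation: exchange at −78 °C is far faster than any deprotonation or attack on the acetal, and the acetic acid-buffered oxidation spares both the MOM ether and the electron-rich phenol, whose oxygen (para to OMOM) is the future O1.

**Step 5**
Reactants: 9 2,3,5-trimethoxy-4-(methoxymethoxy)phenol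
Product: 10 2-iodo-3,5,6-trimethoxy-4-(methoxymethoxy)phenol
Conditions: NIS (1.0 equiv), dry MeCN, −20 → 0 °C, dark
Reagents that add atoms: N-iodosuccinimide O=C1CCC(=O)N1I
Why: Electrophilic aromatic iodination: only one ring C–H is left, it is ortho to the free hydroxyl and to a methoxy group, and a neutral iodonium donor in a dry aprotic solvent leaves the acetal intact and offers no nucleophile for oxidative dearomatisation of the hydroquinone monoether.

**Step 6**
Reactants: 11 2-hydroxy-6-methoxybenzaldehyde
Product: 12 2-methoxy-6-(methoxymethoxy)benzaldehyde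
Conditions: MOMCl, i-Pr2NEt, CH2Cl2, 0 °C → rt
Reagents that add atoms: chloromethyl methyl ether COCCl
Why: MOM protection by O-alkylation: the amine base breaks the hydrogen bond to the aldehyde and the phenoxide is capped, which keeps the 2'-oxygen from adding to the alkyne later.

**Step 7**
Reactants: 12 2-methoxy-6-(methoxymethoxy)benzaldehyde
Product: 13 2-ethynyl-1-methoxy-3-(methoxymethoxy)benzene
Conditions: dimethyl (1-diazo-2-oxopropyl)phosphonate, K2CO3, MeOH, 0 °C → rt
Reagents that add atoms: dimethyl (1-diazo-2-oxopropyl)phosphonate CC(=O)C(=[N+]=[N-])P(=O)(OC)OC (the terminal alkyne carbon)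
Why: Seyferth–Gilbert homologation in the Ohira–Bestmann variant: methanolysis of the reagent gives the diazomethylphosphonate anion, which olefinates the non-enolisable aldehyde, and loss of nitrogen with 1,2-hydrogen shift gives the terminal alkyne under conditions too mild to touch the MOM ether.

**Step 8**
Reactants: 10 2-iodo-3,5,6-trimethoxy-4-(methoxymethoxy)phenol; 13 2-ethynyl-1-methoxy-3-(methoxymethoxy)benzene; 14 carbon monoxide
Product: 17 5,7,8,6'-tetramethoxy-6,2'-bis(methoxymethoxy)flavone, via hydroxyaryl ynone 15 (not isolated), via diethylamino enaminone 16 (not isolated)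
Conditions: PdCl2(dppf) (5 mol %), CO (20 bar), degassed Et2NH, 100 °C, autoclave, no copper
Reagents that add atoms: carbon monoxide [C-]#[O+] (compound 14, already listed as reactant; becomes C4 and its oxygen); diethylamine CCNCC (enters intermediate 16 only and leaves again on ring closure)
Why: Carbonylative Sonogashira coupling followed by annulation, the known reaction of 2-iodophenols with terminal arylacetylenes and CO in a secondary amine: Pd(0) inserts into the C–I bond of 10, the electron-rich aryl migrates onto bound CO (C4a–C4), and the aroyl–Pd species takes up the amine-deprotonated alkyne 13 and reductively eliminates (C4–C3) to ynone 15. Diethylamine adds in conjugate fashion to 15 to give the push–pull enaminone 16, whose β-carbon (future C2) is then attacked by the neighbouring phenol oxygen (O1–C2) with expulsion of the amine. The only ring closed is the pyranone C ring, by a 6-endo addition–elimination, and no stereocentre is created. Three selectivities are needed: CO uptake before alkyne transfer, alkyne transfer before aminolysis of the aroyl–Pd, and 6-endo rather than 5-exo closure. The first is served by CO pressure, the absence of copper and the ready migration and steric relief of the di-ortho-substituted aryl, the second by the two ortho substituents that shield the acyl carbon from the bulky amine, and the third by routing the closure through 16, in which only the β-carbon is electrophilic. Substrate 10 offers one iodine next to one free hydroxyl, and the MOM groups on O6 and O2' keep those oxygens out of competing cyclisations (a free B-ring phenol next to the alkyne would close to a benzofuran).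

**Step 9**
Reactants: 17 5,7,8,6'-tetramethoxy-6,2'-bis(methoxymethoxy)flavone
Product: 18 6,2'-dihydroxy-5,7,8,6'-tetramethoxyflavone
Conditions: 3 M aq. HCl, MeOH, 45 °C
Reagents that add atoms: none
Why: Acid-catalysed acetal cleavage (MOM removal): both aryl MOM ethers ionise to a methoxymethyl cation that methanol captures, whereas the aryl methyl ethers, including the peri 5-OMe that only chelating Lewis acids would strip, are inert to dilute protic acid, and the mild temperature avoids opening and re-closure of the pyranone through the freed 2'-OH.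

**Compound list**
1 | 1,2,4-trimethoxybenzene | COc1ccc(OC)c(OC)c1 | starting material
2 | (2,3,6-trimethoxyphenyl)lithium | [Li]c1c(OC)ccc(OC)c1OC | intermediate (not isolated)
3 | dimethyl (2,3,6-trimethoxyphenyl)boronate | COB(OC)c1c(OC)ccc(OC)c1OC | intermediate (not isolated)
4 | 2,3,6-trimethoxyphenol | COc1ccc(OC)c(OC)c1O | intermediate
5 | 4-bromo-2,3,6-trimethoxyphenol | COc1cc(Br)c(OC)c(OC)c1O | intermediate
6 | 1-bromo-2,3,5-trimethoxy-4-(methoxymethoxy)benzene | COCOc1c(OC)cc(Br)c(OC)c1OC | intermediate
7 | [2,3,5-trimethoxy-4-(methoxymethoxy)phenyl]lithium | COCOc1c(OC)cc([Li])c(OC)c1OC | intermediate (not isolated)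
8 | dimethyl [2,3,5-trimethoxy-4-(methoxymethoxy)phenyl]boronate | COCOc1c(OC)cc(B(OC)OC)c(OC)c1OC | intermediate (not isolated)
9 | 2,3,5-trimethoxy-4-(methoxymethoxy)phenol | COCOc1c(OC)cc(O)c(OC)c1OC | intermediate
10 | 2-iodo-3,5,6-trimethoxy-4-(methoxymethoxy)phenol | COCOc1c(OC)c(I)c(O)c(OC)c1OC | intermediate
11 | 2-hydroxy-6-methoxybenzaldehyde | COc1cccc(O)c1C=O | starting material
12 | 2-methoxy-6-(methoxymethoxy)benzaldehyde | COCOc1cccc(OC)c1C=O | intermediate
13 | 2-ethynyl-1-methoxy-3-(methoxymethoxy)benzene | COCOc1cccc(OC)c1C#C | intermediate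
14 | carbon monoxide | [C-]#[O+] | starting material
15 | 1-[2-hydroxy-3,4,6-trimethoxy-5-(methoxymethoxy)phenyl]-3-[2-methoxy-6-(methoxymethoxy)phenyl]prop-2-yn-1-one | COCOc1cccc(OC)c1C#CC(=O)c1c(O)c(OC)c(OC)c(OCOC)c1OC | intermediate (not isolated)
16 | (E)-3-(diethylamino)-1-[2-hydroxy-3,4,6-trimethoxy-5-(methoxymethoxy)phenyl]-3-[2-methoxy-6-(methoxymethoxy)phenyl]prop-2-en-1-one (push–pull alkene, geometry labile and without consequence) | CCN(CC)/C(=C/C(=O)c1c(O)c(OC)c(OC)c(OCOC)c1OC)c1c(OC)cccc1OCOC | intermediate (not isolated)
17 | 5,7,8-trimethoxy-6-(methoxymethoxy)-2-[2-methoxy-6-(methoxymethoxy)phenyl]-4H-chromen-4-one | COCOc1cccc(OC)c1-c1cc(=O)c2c(OC)c(OCOC)c(OC)c(OC)c2o1 | intermediate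
18 | 6-hydroxy-2-(2-hydroxy-6-methoxyphenyl)-5,7,8-trimethoxy-4H-chromen-4-one (6,2'-dihydroxy-5,7,8,6'-tetramethoxyflavone) | COc1cccc(O)c1-c1cc(=O)c2c(OC)c(O)c(OC)c(OC)c2o1 | target

**Total step count:** 9
**Longest linear sequence:** 7 (steps 1–5, 8, 9)

**Steps most likely to fail**

1. **Step 8.**
   - Risks: slow oxidative addition at a C–I bond flanked by two oxygen substituents on a very electron-rich ring, alkyne transfer before CO uptake, aminolysis of the aroyl–palladium, reductive loss of iodine, or 5-exo closure.
   - Fallback (sets out from 9 and 13, returns at 17): C4 is brought in as a formyl carbon instead of CO. Magnesium-mediated ortho-formylation of 9 (MgCl2, Et3N, paraformaldehyde, MeCN, reflux; Casnati–Skattebøl) should give 2-hydroxy-3,4,6-trimethoxy-5-(methoxymethoxy)benzaldehyde F1. Silylation (TBSCl, imidazole, DMF) converts it to its O-TBS ether F2. Alkyne 13 is deprotonated (n-BuLi, THF, −78 °C) to the lithium acetylide F3. This adds to F2 and, after NH4Cl quench, should give the racemic propargylic alcohol F4, whose carbinol centre disappears in the next operation. Oxidation (MnO2, CH2Cl2, or buffered Dess–Martin periodinane) should give the silyl-protected ynone F5. TBAF in THF containing Et2NH then unmasks ynone 15, which should close through 16 to 17 as in the main route.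

2. **Step 5.**
   - Risk: two-electron oxidation of the hydroquinone monoether by the iodonium source, with loss of the MOM group, in place of C–H substitution.
   - Fallback (sets out from 9, returns at 10): the C–I bond is made from a carbanion rather than by electrophilic substitution. Phenol 9 is protected (SEMCl, i-Pr2NEt, CH2Cl2) as the SEM ether F6. n-BuLi (THF, 0 °C) removes the only ring proton, which lies between OSEM and OMe (directed ortho-metalation), to give the aryllithium F7. Iodine at −78 °C should give the iodinated SEM ether F8. TBAF (THF, 50 °C) removes the SEM group alone, since the MOM group has no silicon handle, and returns 10.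

3. **Step 2.**
   - Risks: poor site selectivity between C4 and C5, a second bromination, or oxidative dearomatisation of the electron-rich phenol.
   - Fallback (sets out from 4, returns at 9, bypassing 5–8): the para oxygen is installed directly by oxidation. Teuber oxidation of 4 (Fremy's salt, aq. KH2PO4/acetone) should give 2,3,5-trimethoxy-1,4-benzoquinone F9. Reduction with Na2S2O4 gives 2,3,5-trimethoxybenzene-1,4-diol F10. One equivalent of TBSCl (imidazole, CH2Cl2, 0 °C) should silylate the less hindered hydroxyl, the one with an ortho hydrogen, to give 4-(tert-butyldimethylsilyloxy)-2,3,6-trimethoxyphenol F11. MOMCl/i-Pr2NEt caps the remaining doubly flanked hydroxyl to give the mixed TBS/MOM bis-ether F12. TBAF (THF, 0 °C) then releases 9.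

**Further compounds**
F1 | step 8 | 2-hydroxy-3,4,6-trimethoxy-5-(methoxymethoxy)benzaldehyde | COCOc1c(OC)c(C=O)c(O)c(OC)c1OC
F2 | step 8 | 2-(tert-butyldimethylsilyloxy)-3,4,6-trimethoxy-5-(methoxymethoxy)benzaldehyde | COCOc1c(OC)c(C=O)c(O[Si](C)(C)C(C)(C)C)c(OC)c1OC
F3 | step 8 | {[2-methoxy-6-(methoxymethoxy)phenyl]ethynyl}lithium | COCOc1cccc(OC)c1C#C[Li]
F4 | step 8 | (±)-1-[2-(tert-butyldimethylsilyloxy)-3,4,6-trimethoxy-5-(methoxymethoxy)phenyl]-3-[2-methoxy-6-(methoxymethoxy)phenyl]prop-2-yn-1-ol | COCOc1cccc(OC)c1C#CC(O)c1c(O[Si](C)(C)C(C)(C)C)c(OC)c(OC)c(OCOC)c1OC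
F5 | step 8 | 1-[2-(tert-butyldimethylsilyloxy)-3,4,6-trimethoxy-5-(methoxymethoxy)phenyl]-3-[2-methoxy-6-(methoxymethoxy)phenyl]prop-2-yn-1-one | COCOc1cccc(OC)c1C#CC(=O)c1c(O[Si](C)(C)C(C)(C)C)c(OC)c(OC)c(OCOC)c1OC
F6 | step 5 | 1,2,4-trimethoxy-3-(methoxymethoxy)-6-{[2-(trimethylsilyl)ethoxy]methoxy}benzene | COCOc1c(OC)cc(OCOCC[Si](C)(C)C)c(OC)c1OC
F7 | step 5 | (2,4,5-trimethoxy-3-(methoxymethoxy)-6-{[2-(trimethylsilyl)ethoxy]methoxy}phenyl)lithium | COCOc1c(OC)c([Li])c(OCOCC[Si](C)(C)C)c(OC)c1OC
F8 | step 5 | 1-iodo-2,4,5-trimethoxy-3-(methoxymethoxy)-6-{[2-(trimethylsilyl)ethoxy]methoxy}benzene | COCOc1c(OC)c(I)c(OCOCC[Si](C)(C)C)c(OC)c1OC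
F9 | step 2 | 2,3,5-trimethoxy-1,4-benzoquinone | COC1=CC(=O)C(OC)=C(OC)C1=O
F10 | step 2 | 2,3,5-trimethoxybenzene-1,4-diol | COc1cc(O)c(OC)c(OC)c1O
F11 | step 2 | 4-(tert-butyldimethylsilyloxy)-2,3,6-trimethoxyphenol | COc1cc(O[Si](C)(C)C(C)(C)C)c(OC)c(OC)c1O
F12 | step 2 | tert-butyldimethyl[2,3,5-trimethoxy-4-(methoxymethoxy)phenoxy]silane | COCOc1c(OC)cc(O[Si](C)(C)C(C)(C)C)c(OC)c1OC
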